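**Plan**

- Lettering: rings A to F run from the 2,4,6-trihydroxyphenoxy end to the 3,4,5-trihydroxyphenyl end, and in every ring position 1 is the carbon whose ether oxygen points towards the ring A end (in ring A, the carbon bearing its only ether oxygen). The five ether bridges join position 1 of ring A to position 1 of ring B, position 6 of ring B to position 1 of ring C, position 4 of ring C to position 1 of ring D, position 6 of ring D to position 1 of ring E, and position 4 of ring E to position 1 of ring F. All sixteen hydroxyl groups are carried as methyl ethers and freed in the last step.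
- Cuts: first the two ortho-ether bridges (ring B to ring C and ring D to ring E), giving an AB, a CD and an EF unit. Then the two bridges at position 4 of rings C and E, which both lead back to one aldehyde made from syringaldehyde. Last, ring A itself, at the bonds between its positions 2 and 3 and between its positions 5 and 6.
- Enabling feature: position 1 of ring A carries the ether oxygen and lies between the hydroxylated positions 2 and 6, which is the central carbon of an aryloxymalonate between its two acyl carbons. Positions 3, 4 and 5 of ring A are the C–C(O)–C unit of an acetonedicarboxylate, so ring A can be grown on the oxygen of ring B by a double Claisen condensation that leaves esters on positions 3 and 5.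
- Forward: ring B phenol → aryloxymalonate → ring A closed → methylation → iodination at position 6 of ring B, with the two esters keeping ring A silent. In parallel the common CD/EF aldehyde is split into an EF phenol and a CD iodide. Ullmann couplings join CD to EF and then AB to CDEF; ester hydrolysis, decarboxylation and BBr3 finish.
- Stereochemistry: the target has no stereocentre, so nothing has to be set.

Key step: step 2

Remark: it is assumed that the sixteen aryl methyl ethers can be cleaved together at the end, since the molecule then holds no other bond that BBr3 attacks.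

**Route**

Step 1
Reactants: 1 3,4,5-trimethoxyphenol; 2 diethyl chloromalonate
Product: 3 diethyl 2-(3,4,5-trimethoxyphenoxy)malonate
Conditions: K2CO3, acetone, reflux
Reagents that add atoms: none
Why: Williamson O-alkylation (SN2) of a phenoxide with an α-halomalonate is a standard entry to aryloxymalonates; the chloride is preferred to the bromide so that the electron-rich ring is not halogenated by the reagent.

Step 2
Reactants: 3 diethyl 2-(3,4,5-trimethoxyphenoxy)malonate; 4 diethyl acetonedicarboxylate
Product: 6 diethyl 2,4,6-trihydroxy-5-(3,4,5-trimethoxyphenoxy)isophthalate, via acyclic diketo triester 5 (not isolated)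
Conditions: 4 added slowly to 3 (1.3 equiv), NaOEt (2.2 equiv), xylene, 140 °C, EtOH distilled off; then cold 1 M HCl
Reagents that add atoms: none
Why: Ethoxide deprotonates 4 at a doubly activated methylene, and this enolate attacks one ester carbonyl of 3 with loss of ethoxide (crossed Claisen condensation, forming the bond between positions 2 and 3 of ring A) to give 5 as its stabilised enolate. The second methylene carbon of the acetonedicarboxylate part then adds to the remaining malonate ester in a 6-exo-trig Dieckmann closure (forming the bond between positions 6 and 5 of ring A), and the cyclohexanetrione so formed tautomerises to the aromatic triol, whose phenoxide salt is the thermodynamic sink. The closest known reaction is the alkoxide-mediated condensation of malonic esters with acetonedicarboxylic esters to phloroglucinol dicarboxylates. No stereocentre is formed, since the CH(OAr) carbon of 3 and 5 ends as the sp2 carbon at position 1 of ring A. The step needs C-acylation over O-acylation and crossed over self-condensation of 4: lactone formation through oxygen is reversible under ethoxide while aromatisation is not, and slow addition of 4 to an excess of 3 keeps its self-condensation down. Distilling off ethanol pulls both Claisen equilibria forward, and because the ether oxygen was attached by SN2 in step 1, the hindered position 1 of ring A never has to be arylated.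

Step 3
Reactants: 6 diethyl 2,4,6-trihydroxy-5-(3,4,5-trimethoxyphenoxy)isophthalate
Product: 7 diethyl 2,4,6-trimethoxy-5-(3,4,5-trimethoxyphenoxy)isophthalate
Conditions: Me2SO4 (4 equiv), K2CO3, acetone, reflux
Reagents that add atoms: dimethyl sulfate, COS(=O)(=O)OC
Why: Exhaustive Williamson O-methylation of hydrogen-bonded salicylate-type phenols with a hard methylating agent; every carbon of ring A is substituted, so C-methylation could only occur with loss of aromaticity and should not compete.

Step 4
Reactants: 7 diethyl 2,4,6-trimethoxy-5-(3,4,5-trimethoxyphenoxy)isophthalate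
Product: 8 diethyl 5-(2-iodo-3,4,5-trimethoxyphenoxy)-2,4,6-trimethoxyisophthalate
Conditions: NIS (1.05 equiv), TFA (cat.), MeCN, 0 °C to rt
Reagents that add atoms: N-iodosuccinimide, O=C1CCC(=O)N1I
Why: Electrophilic aromatic iodination; ring A has no free position and is deactivated by its two esters, so only ring B can react, at its position 6 (equivalent to its position 2), which is ortho to the aryloxy group and a methoxy group and para to another, and one equivalent of reagent should stop at the monoiodide.

Step 5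
Reactants: 9 syringaldehyde (4-hydroxy-3,5-dimethoxybenzaldehyde); 10 3,4,5-trimethoxyphenylboronic acid
Product: 11 3,5-dimethoxy-4-(3,4,5-trimethoxyphenoxy)benzaldehyde
Conditions: Cu(OAc)2 (1.0 equiv), pyridine (5 equiv), 4 Å MS, CH2Cl2, O2 (1 atm), rt
Reagents that add atoms: none
Why: Chan–Lam oxidative O-arylation tolerates phenols with two ortho substituents and an aldehyde, and the boronic acid partner is unhindered; O2 is the terminal oxidant, so the copper salt returns to its divalent state.

Step 6
Reactants: 11 3,5-dimethoxy-4-(3,4,5-trimethoxyphenoxy)benzaldehyde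
Product: 13 3,5-dimethoxy-4-(3,4,5-trimethoxyphenoxy)phenol, via aryl formate 12 (not isolated)
Conditions: mCPBA, CH2Cl2, 0 °C to rt; then K2CO3 (cat.), MeOH, rt
Reagents that add atoms: 3-chloroperbenzoic acid, OOC(=O)c1cccc(Cl)c1
Why: Baeyer–Villiger (Dakin-type) oxidation of a benzaldehyde with a para oxygen donor proceeds by aryl migration, as in the conversion of 3,4,5-trimethoxybenzaldehyde into 3,4,5-trimethoxyphenol; the formate is then cleaved by mild methanolysis.

Step 7
Reactants: 11 3,5-dimethoxy-4-(3,4,5-trimethoxyphenoxy)benzaldehyde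
Product: 14 4-(2-iodo-3,4,5-trimethoxyphenoxy)-3,5-dimethoxybenzaldehyde
Conditions: NIS (1.05 equiv), TFA (cat.), MeCN, 0 °C to rt
Reagents that add atoms: N-iodosuccinimide, O=C1CCC(=O)N1I
Why: Electrophilic aromatic iodination; ring D carries four oxygen donors and no acceptor, whereas ring C is deactivated by the formyl group, so iodine should enter at position 6 of ring D (equivalent to its position 2).

Step 8
Reactants: 14 4-(2-iodo-3,4,5-trimethoxyphenoxy)-3,5-dimethoxybenzaldehyde; 13 3,5-dimethoxy-4-(3,4,5-trimethoxyphenoxy)phenol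
Product: 15 4-{2-[3,5-dimethoxy-4-(3,4,5-trimethoxyphenoxy)phenoxy]-3,4,5-trimethoxyphenoxy}-3,5-dimethoxybenzaldehyde
Conditions: CuI (20 mol%), picolinic acid (40 mol%), K3PO4 (2 equiv), DMSO, 90 °C
Reagents that add atoms: none
Why: Ullmann-type copper-catalysed diaryl ether synthesis; the picolinic acid system is suited to ortho-substituted aryl iodides, the phenol is electron-rich and unhindered (positions 2 and 6 of ring E are CH), and an aldehyde without α-hydrogen should survive phosphate base.

Step 9
Reactants: 15 4-{2-[3,5-dimethoxy-4-(3,4,5-trimethoxyphenoxy)phenoxy]-3,4,5-trimethoxyphenoxy}-3,5-dimethoxybenzaldehyde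
Product: 17 4-{2-[3,5-dimethoxy-4-(3,4,5-trimethoxyphenoxy)phenoxy]-3,4,5-trimethoxyphenoxy}-3,5-dimethoxyphenol, via tetrameric aryl formate 16 (not isolated)
Conditions: mCPBA, CH2Cl2, 0 °C to rt; then K2CO3 (cat.), MeOH, rt
Reagents that add atoms: 3-chloroperbenzoic acid, OOC(=O)c1cccc(Cl)c1
Why: The same Baeyer–Villiger (Dakin-type) aryl migration as in step 6, on the identical 3,5-dimethoxy-4-aryloxybenzaldehyde unit; the fully alkoxylated rings D, E and F should be far slower to oxidise than the aldehyde.

Step 10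
Reactants: 8 diethyl 5-(2-iodo-3,4,5-trimethoxyphenoxy)-2,4,6-trimethoxyisophthalate; 17 4-{2-[3,5-dimethoxy-4-(3,4,5-trimethoxyphenoxy)phenoxy]-3,4,5-trimethoxyphenoxy}-3,5-dimethoxyphenol
Product: 18 diethyl 5-[2-(4-{2-[3,5-dimethoxy-4-(3,4,5-trimethoxyphenoxy)phenoxy]-3,4,5-trimethoxyphenoxy}-3,5-dimethoxyphenoxy)-3,4,5-trimethoxyphenoxy]-2,4,6-trimethoxyisophthalate
Conditions: CuI (20 mol%), picolinic acid (40 mol%), K3PO4 (2 equiv), DMSO, 90 °C
Reagents that add atoms: none
Why: The same Ullmann-type etherification as in step 8, now forming the bridge from position 6 of ring B to position 1 of ring C; the phenol is again unhindered at positions 2 and 6 of ring C, and the shielded ethyl esters should be inert to phosphate in DMSO.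

Step 11
Reactants: 18 the hexameric diester
Product: 19 5-[2-(4-{2-[3,5-dimethoxy-4-(3,4,5-trimethoxyphenoxy)phenoxy]-3,4,5-trimethoxyphenoxy}-3,5-dimethoxyphenoxy)-3,4,5-trimethoxyphenoxy]-2,4,6-trimethoxyisophthalic acid
Conditions: KOH (excess), EtOH/H2O, reflux; then 1 M HCl, 0 °C
Reagents that add atoms: potassium hydroxide, [K+].[OH-]
Why: Ester saponification; the esters are flanked by methoxy groups and will need forcing, which is acceptable because aryl and methyl ethers are the only other functions and the ether oxygen on position 1 of ring A is meta to both esters, so it is not activated towards displacement.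

Step 12
Reactants: 19 the hexameric diacid
Product: 20 hexadeca-O-methyl ether of the target
Conditions: Ag2CO3 (20 mol%), AcOH (10 mol%), DMSO, 120 °C
Reagents that add atoms: none
Why: Silver-catalysed protodecarboxylation of benzoic acids with two ortho substituents; each carboxyl group sits between two methoxy groups, the substitution pattern that reacts most readily in this reaction.

Step 13
Reactants: 20 hexadeca-O-methyl ether of the target
Product: 21 the target, CNP0218077.0
Conditions: BBr3 (40 equiv), CH2Cl2, −78 °C to rt; then degassed H2O, under Ar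
Reagents that add atoms: none
Why: Lewis-acid cleavage of aryl methyl ethers with BBr3 leaves diaryl ether bonds intact; the free polyphenol should be handled under argon because its pyrogallol units are prone to air oxidation.

**Compound list**

1 | 3,4,5-trimethoxyphenol | COc1cc(O)cc(OC)c1OC | starting material
2 | diethyl chloromalonate | CCOC(=O)C(Cl)C(=O)OCC | starting material
3 | diethyl 2-(3,4,5-trimethoxyphenoxy)malonate | CCOC(=O)C(Oc1cc(OC)c(OC)c(OC)c1)C(=O)OCC | intermediate
4 | diethyl acetonedicarboxylate (diethyl 3-oxopentanedioate) | CCOC(=O)CC(=O)CC(=O)OCC | starting material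
5 | diethyl 2-[3-ethoxy-3-oxo-2-(3,4,5-trimethoxyphenoxy)propanoyl]-3-oxopentanedioate (acyclic diketo triester, mixture of tautomers and stereoisomers) | CCOC(=O)CC(=O)C(C(=O)OCC)C(=O)C(Oc1cc(OC)c(OC)c(OC)c1)C(=O)OCC | intermediate
6 | diethyl 2,4,6-trihydroxy-5-(3,4,5-trimethoxyphenoxy)isophthalate | CCOC(=O)c1c(O)c(Oc2cc(OC)c(OC)c(OC)c2)c(O)c(C(=O)OCC)c1O | intermediate
7 | diethyl 2,4,6-trimethoxy-5-(3,4,5-trimethoxyphenoxy)isophthalate | CCOC(=O)c1c(OC)c(Oc2cc(OC)c(OC)c(OC)c2)c(OC)c(C(=O)OCC)c1OC | intermediate
8 | diethyl 5-(2-iodo-3,4,5-trimethoxyphenoxy)-2,4,6-trimethoxyisophthalate | CCOC(=O)c1c(OC)c(Oc2cc(OC)c(OC)c(OC)c2I)c(OC)c(C(=O)OCC)c1OC | intermediate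
9 | syringaldehyde (4-hydroxy-3,5-dimethoxybenzaldehyde) | COc1cc(C=O)cc(OC)c1O | starting material
10 | 3,4,5-trimethoxyphenylboronic acid | COc1cc(B(O)O)cc(OC)c1OC | starting material
11 | 3,5-dimethoxy-4-(3,4,5-trimethoxyphenoxy)benzaldehyde | COc1cc(C=O)cc(OC)c1Oc1cc(OC)c(OC)c(OC)c1 | intermediate
12 | 3,5-dimethoxy-4-(3,4,5-trimethoxyphenoxy)phenyl formate | COc1cc(OC=O)cc(OC)c1Oc1cc(OC)c(OC)c(OC)c1 | intermediate
13 | 3,5-dimethoxy-4-(3,4,5-trimethoxyphenoxy)phenol | COc1cc(O)cc(OC)c1Oc1cc(OC)c(OC)c(OC)c1 | intermediate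
14 | 4-(2-iodo-3,4,5-trimethoxyphenoxy)-3,5-dimethoxybenzaldehyde | COc1cc(C=O)cc(OC)c1Oc1cc(OC)c(OC)c(OC)c1I | intermediate
15 | 4-{2-[3,5-dimethoxy-4-(3,4,5-trimethoxyphenoxy)phenoxy]-3,4,5-trimethoxyphenoxy}-3,5-dimethoxybenzaldehyde | O=Cc1cc(OC)c(Oc2cc(OC)c(OC)c(OC)c2Oc2cc(OC)c(Oc3cc(OC)c(OC)c(OC)c3)c(OC)c2)c(OC)c1 | intermediate
16 | 4-{2-[3,5-dimethoxy-4-(3,4,5-trimethoxyphenoxy)phenoxy]-3,4,5-trimethoxyphenoxy}-3,5-dimethoxyphenyl formate | O=COc1cc(OC)c(Oc2cc(OC)c(OC)c(OC)c2Oc2cc(OC)c(Oc3cc(OC)c(OC)c(OC)c3)c(OC)c2)c(OC)c1 | intermediate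
17 | 4-{2-[3,5-dimethoxy-4-(3,4,5-trimethoxyphenoxy)phenoxy]-3,4,5-trimethoxyphenoxy}-3,5-dimethoxyphenol | Oc1cc(OC)c(Oc2cc(OC)c(OC)c(OC)c2Oc2cc(OC)c(Oc3cc(OC)c(OC)c(OC)c3)c(OC)c2)c(OC)c1 | intermediate
18 | diethyl 5-[2-(4-{2-[3,5-dimethoxy-4-(3,4,5-trimethoxyphenoxy)phenoxy]-3,4,5-trimethoxyphenoxy}-3,5-dimethoxyphenoxy)-3,4,5-trimethoxyphenoxy]-2,4,6-trimethoxyisophthalate | CCOC(=O)c1c(OC)c(Oc2cc(OC)c(OC)c(OC)c2Oc2cc(OC)c(Oc3cc(OC)c(OC)c(OC)c3Oc3cc(OC)c(Oc4cc(OC)c(OC)c(OC)c4)c(OC)c3)c(OC)c2)c(OC)c(C(=O)OCC)c1OC | intermediate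
19 | 5-[2-(4-{2-[3,5-dimethoxy-4-(3,4,5-trimethoxyphenoxy)phenoxy]-3,4,5-trimethoxyphenoxy}-3,5-dimethoxyphenoxy)-3,4,5-trimethoxyphenoxy]-2,4,6-trimethoxyisophthalic acid | OC(=O)c1c(OC)c(Oc2cc(OC)c(OC)c(OC)c2Oc2cc(OC)c(Oc3cc(OC)c(OC)c(OC)c3Oc3cc(OC)c(Oc4cc(OC)c(OC)c(OC)c4)c(OC)c3)c(OC)c2)c(OC)c(C(=O)O)c1OC | intermediate
20 | hexadeca-O-methyl ether of the target (rings A to F, all hydroxyl groups as OMe) | COc1cc(OC)c(Oc2cc(OC)c(OC)c(OC)c2Oc2cc(OC)c(Oc3cc(OC)c(OC)c(OC)c3Oc3cc(OC)c(Oc4cc(OC)c(OC)c(OC)c4)c(OC)c3)c(OC)c2)c(OC)c1 | intermediate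
21 | CNP0218077.0 (achiral hexameric phlorotannin) | Oc1cc(O)c(Oc2cc(O)c(O)c(O)c2Oc2cc(O)c(Oc3cc(O)c(O)c(O)c3Oc3cc(O)c(Oc4cc(O)c(O)c(O)c4)c(O)c3)c(O)c2)c(O)c1 | target

**Step count**

Total: 13 steps. Longest linear sequence: 8 steps (steps 1–4 and 10–13; the branch through steps 5, 7, 8, 9 and 10–13 is equally long).

**Steps most likely to fail**

Step 2. The aryloxymalonate is partly deprotonated under the reaction conditions and is then a poor acyl donor, so self-condensation of the acetonedicarboxylate or a stall at the open-chain stage may outrun the double Claisen sequence. The fallback sets out from 3 and 4 and returns at 6, making the same two bonds one at a time. One ester of 3 would be saponified (KOH, 1.0 equiv, EtOH, 0 °C) to the half ester 3-ethoxy-3-oxo-2-(3,4,5-trimethoxyphenoxy)propanoic acid F1. Oxalyl chloride with catalytic DMF would convert this into ethyl 3-chloro-3-oxo-2-(3,4,5-trimethoxyphenoxy)propanoate F2. Irreversible C-acylation of the magnesium enolate of 4 with F2 (MgCl2, Et3N, MeCN, 0 °C) should give 5 as an isolated compound. A separate Dieckmann closure (NaOEt, EtOH, reflux) would then deliver 6.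

Step 10. Oxidative addition at position 6 of ring B may be slow because the iodide lies between the ether to the fully substituted ring A and a methoxy group, so reductive loss of iodine may take over. The fallback sets out from 7 and 17 and returns at 18 with the polarity reversed. Rieche formylation of 7 (Cl2CHOMe, TiCl4, CH2Cl2, −20 °C) should give diethyl 5-(2-formyl-3,4,5-trimethoxyphenoxy)-2,4,6-trimethoxyisophthalate F3. Baeyer–Villiger oxidation with mCPBA would lead to diethyl 5-[2-(formyloxy)-3,4,5-trimethoxyphenoxy]-2,4,6-trimethoxyisophthalate F4, and methanolysis (K2CO3 cat., MeOH, 0 °C) to diethyl 5-(2-hydroxy-3,4,5-trimethoxyphenoxy)-2,4,6-trimethoxyisophthalate F5. Phenol 17 would be converted (Tf2O, pyridine, CH2Cl2, 0 °C) into 4-{2-[3,5-dimethoxy-4-(3,4,5-trimethoxyphenoxy)phenoxy]-3,4,5-trimethoxyphenoxy}-3,5-dimethoxyphenyl trifluoromethanesulfonate F6. A palladium-catalysed C–O coupling of F5 with F6 (Pd(OAc)2, 2-(di-tert-butylphosphino)-2',4',6'-triisopropylbiphenyl, K3PO4, toluene, 100 °C) would then give 18, with the hindered partner on the phenol side and the unhindered one as electrophile.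

Step 8. Protodeiodination may compete with C–O bond formation at the doubly ortho-substituted position 6 of ring D, and the aldehyde may degrade slowly on prolonged heating with base. The fallback sets out from 13 and 9 and returns at 15, forming the bridge between rings D and E before the bulky ring C is attached. Commercial 5-bromo-1,2,3-trimethoxybenzene (COc1cc(Br)cc(OC)c1OC) would be iodinated (NIS, TFA cat., MeCN) to 1-bromo-2-iodo-3,4,5-trimethoxybenzene F7. Its iodide would be coupled selectively with 13 (CuI, picolinic acid, K3PO4, DMSO, 80 °C) to give 1-bromo-2-[3,5-dimethoxy-4-(3,4,5-trimethoxyphenoxy)phenoxy]-3,4,5-trimethoxybenzene F8. Bromine–lithium exchange and borylation (n-BuLi, THF, −78 °C; B(OiPr)3; dilute HCl) should give {2-[3,5-dimethoxy-4-(3,4,5-trimethoxyphenoxy)phenoxy]-3,4,5-trimethoxyphenyl}boronic acid F9. Chan–Lam coupling of F9 with syringaldehyde 9 (Cu(OAc)2, pyridine, 4 Å MS, CH2Cl2, O2, rt) would close the bridge between rings C and D and give 15.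

**Further compounds**

F1 | step 2 | 3-ethoxy-3-oxo-2-(3,4,5-trimethoxyphenoxy)propanoic acid (racemic) | CCOC(=O)C(Oc1cc(OC)c(OC)c(OC)c1)C(=O)O
F2 | step 2 | ethyl 3-chloro-3-oxo-2-(3,4,5-trimethoxyphenoxy)propanoate (racemic) | CCOC(=O)C(Oc1cc(OC)c(OC)c(OC)c1)C(Cl)=O
F3 | step 10 | diethyl 5-(2-formyl-3,4,5-trimethoxyphenoxy)-2,4,6-trimethoxyisophthalate | CCOC(=O)c1c(OC)c(Oc2cc(OC)c(OC)c(OC)c2C=O)c(OC)c(C(=O)OCC)c1OC
F4 | step 10 | diethyl 5-[2-(formyloxy)-3,4,5-trimethoxyphenoxy]-2,4,6-trimethoxyisophthalate | CCOC(=O)c1c(OC)c(Oc2cc(OC)c(OC)c(OC)c2OC=O)c(OC)c(C(=O)OCC)c1OC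
F5 | step 10 | diethyl 5-(2-hydroxy-3,4,5-trimethoxyphenoxy)-2,4,6-trimethoxyisophthalate | CCOC(=O)c1c(OC)c(Oc2cc(OC)c(OC)c(OC)c2O)c(OC)c(C(=O)OCC)c1OC
F6 | step 10 | 4-{2-[3,5-dimethoxy-4-(3,4,5-trimethoxyphenoxy)phenoxy]-3,4,5-trimethoxyphenoxy}-3,5-dimethoxyphenyl trifluoromethanesulfonate | FC(F)(F)S(=O)(=O)Oc1cc(OC)c(Oc2cc(OC)c(OC)c(OC)c2Oc2cc(OC)c(Oc3cc(OC)c(OC)c(OC)c3)c(OC)c2)c(OC)c1
F7 | step 8 | 1-bromo-2-iodo-3,4,5-trimethoxybenzene | COc1cc(Br)c(I)c(OC)c1OC
F8 | step 8 | 1-bromo-2-[3,5-dimethoxy-4-(3,4,5-trimethoxyphenoxy)phenoxy]-3,4,5-trimethoxybenzene | COc1cc(Br)c(Oc2cc(OC)c(Oc3cc(OC)c(OC)c(OC)c3)c(OC)c2)c(OC)c1OC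
F9 | step 8 | {2-[3,5-dimethoxy-4-(3,4,5-trimethoxyphenoxy)phenoxy]-3,4,5-trimethoxyphenyl}boronic acid | COc1cc(B(O)O)c(Oc2cc(OC)c(Oc3cc(OC)c(OC)c(OC)c3)c(OC)c2)c(OC)c1OC
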